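**Retrosynthetic overview**

1. Feature: in the ten-membered carbocycle, the C1 ketone and the C4–C5 oxirane (an epoxidised Z C4=C5 olefin next to the C3 carbinol) are the carbonyl/olefin pair that a heterolytic cut of a transannular C1–C5 bond leaves. The macrocycle is therefore traced back to a trans-fused bicycle of cyclopentane ring A (C1–C5) and a seven-membered ring (C1, C5–C10).
2. Key disconnections: oxirane ⇒ (Z)-4-en-3-ol (hydroxyl-directed peracid epoxidation, last step); ten-membered ring ⇒ γ-hydroxystannane (C1–OH, C4–SnMe3) by tin-assisted oxidative 1,4-fragmentation with Pb(OAc)4.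
3. Tricycle ⇒ ring A aldehyde + fragment 2 (a Z enol triflate): C6–C7 by Ni/Cr coupling with lactonisation in the same pot, C9=C10 by ring-closing metathesis, C10 by C1–OH-directed hydrogenation; both acyl groups are installed before the fragmentation.
4. Building blocks: ring A from (S)-4-silyloxycyclopentenone (source of C3) with tin introduced by Me3SnLi conjugate addition; fragment 2 from (S)-but-3-ene-1,2-diol (source of C8) and methyl 3-hydroxypropanoate; side-chain acid from 4-methylfuran-2(5H)-one.
5. Ring order: ring A (bought) → butenolide → seven-membered ring → ten-membered ring (unveiled by fragmentation, no ring closure) → oxirane.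

Key step: step 23

Remark: germacrane numbering (C1–C15; C12 is the lactone carbonyl, C13 its oxygenated methylene) is used for all intermediates, and the six purchased building blocks are taken to be commercial as drawn.

**Route**

Step 1
Reactants: 1 (S)-4-(tert-butyldimethylsilyloxy)cyclopent-2-en-1-one
Product: 2 trimethylsilyl enol ether of trans-4-(tert-butyldimethylsilyloxy)-3-methylcyclopentanone
Conditions: Me2CuLi (from CuI + 2 MeLi), TMSCl, THF, −78 °C; Et3N, cold aq. NaHCO3 work-up
Reagents that add atoms: lithium dimethylcuprate [Li+].C[Cu-]C; chlorotrimethylsilane C[Si](C)(C)Cl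
Why: Cuprate 1,4-addition with in situ enolate silylation should deliver methyl anti to the silyloxy group and trap the enolate regiospecifically as the silyl enol ether needed for reoxidation; the methyl-bearing centre is transient and C3 is untouched.

Step 2
Reactants: 2 silyl enol ether
Product: 3 (S)-4-(tert-butyldimethylsilyloxy)-3-methylcyclopent-2-en-1-one
Conditions: Pd(OAc)2 (10 mol %), O2 (1 atm), DMSO, 25–40 °C
Reagents that add atoms: none
Why: Saegusa–Ito oxidation, in which the palladium enolate undergoes β-hydride elimination toward the methyl-bearing carbon, should restore the enone with the C15 methyl on C4 and leave the C3 silyl ether alone.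

Step 3
Reactants: 3 methyl enone
Product: 4 (S)-4-(tert-butyldimethylsilyloxy)-2-iodo-3-methylcyclopent-2-en-1-one
Conditions: I2, pyridine, CH2Cl2, 0 → 25 °C
Reagents that add atoms: iodine II
Why: α-Iodination of the enone with iodine/pyridine (iodination–dehydroiodination) should place iodine on the only vinylic C–H, the future C5, under conditions that 4-silyloxycyclopentenones tolerate.

Step 4
Reactants: 4 iodo enone; 5 (tributylstannyl)methanol
Product: 6 (S)-4-(tert-butyldimethylsilyloxy)-2-(hydroxymethyl)-3-methylcyclopent-2-en-1-one
Conditions: Pd(PPh3)4 (5 mol %), dioxane, 90 °C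
Reagents that add atoms: none
Why: Stille coupling of the α-iodo enone, with the oxygen-substituted methyl group transferring from tin in preference to butyl, should install C6 as a hydroxymethyl group.

Step 5
Reactants: 6 hydroxymethyl enone
Product: 7 (S)-4-(tert-butyldimethylsilyloxy)-3-methyl-2-(triethylsilyloxymethyl)cyclopent-2-en-1-one (ring A enone)
Conditions: TESCl, imidazole, CH2Cl2, 0 °C
Reagents that add atoms: chlorotriethylsilane CC[Si](CC)(CC)Cl
Why: Silylation of the primary alcohol gives a primary TES ether that can later be told apart from the secondary TBS ether.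

Step 6
Reactants: 7 ring A enone
Product: 9 β-trimethylstannyl cyclopentanone (Sn on C4 trans to the C3 silyloxy group; C6 arm on C5 cis to Sn), via lithium enolate 8 (not isolated)
Conditions: Me3SnLi (from Me3SnSnMe3 + MeLi, THF, −20 °C), THF, −78 °C; then AcOH, −78 °C
Reagents that add atoms: trimethylstannyllithium [Li][Sn](C)(C)C
Why: Conjugate addition of the stannyl anion to the tetrasubstituted enone should occur anti to the C3 silyloxy group and create the quaternary C4 stannane, and cold protonation of the C1–C5 enolate anti to the C4–Sn bond (the usual sense for β-metalloid-substituted enolates, reinforced by the bulk of Me3Sn) puts H5 trans and the C6 arm cis to tin.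

Step 7
Reactants: 9 stannyl ketone; 10 2-bromopropene
Product: 13 C1 isopropenyl carbinol (C1–OH cis to the C5 arm), via isopropenyllithium 11 (not isolated), via isopropenylcerium dichloride 12 (not isolated)
Conditions: 10, t-BuLi (2 equiv), Et2O, −78 °C; CeCl3, THF, −78 °C; then 9, −78 °C; H2O
Reagents that add atoms: none
Why: 1,2-Addition of the weakly basic organocerium reagent avoids enolisation and loss of the β-silyloxy group, and attack on the carbonyl face opposite the adjacent C5 arm and the C4 stannyl group sets C1 with isopropenyl trans and hydroxyl cis to the C5 arm.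

Step 8
Reactants: 13 isopropenyl carbinol
Product: 15 C6 aldehyde with free C1 hydroxyl, via alkoxysulfonium chloride 14 (not isolated)
Conditions: (COCl)2, DMSO, CH2Cl2, −78 → −40 °C; Et3N, −78 → 0 °C
Reagents that add atoms: none
Why: Swern oxidation in which the activated sulfoxide cleaves the primary triethylsilyl ether selectively and the alkoxysulfonium salt is oxidised in the same pot should spare the secondary TBS ether, the hindered tertiary hydroxyl and the stannane; the β-hydroxy aldehyde is kept cold and used at once to avoid C5 epimerisation and retro-aldol cleavage.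

Step 9
Reactants: 16 methyl 3-hydroxypropanoate
Product: 17 methyl 3-(triethylsilyloxy)propanoate
Conditions: TESCl, imidazole, CH2Cl2, 0 °C
Reagents that add atoms: chlorotriethylsilane CC[Si](CC)(CC)Cl
Why: Routine silylation of the primary alcohol gives an ether that survives low-temperature enolate formation.

Step 10
Reactants: 18 (S)-but-3-ene-1,2-diol
Product: 19 (S)-1,2-bis(triethylsilyloxy)but-3-ene
Conditions: TESCl (2.2 equiv), imidazole, DMF, 0 → 25 °C
Reagents that add atoms: chlorotriethylsilane CC[Si](CC)(CC)Cl
Why: Exhaustive silylation of the diol leaves the future C8 stereocentre untouched.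

Step 11
Reactants: 19 bis-silyl ether
Product: 21 (S)-2-(triethylsilyloxy)but-3-enal, via alkoxysulfonium chloride 20 (not isolated)
Conditions: (COCl)2, DMSO, CH2Cl2, −78 → −40 °C; Et3N, −78 → −20 °C
Reagents that add atoms: none
Why: Swern oxidation with selective cleavage of the primary TES ether beside the secondary one should give the α-silyloxy aldehyde directly; it is used cold and at once because the centre α to the aldehyde is configurationally labile.

Step 12
Reactants: 17 silyloxy ester; 21 α-silyloxy aldehyde
Product: 23 aldol adduct (mixture at C7 and C11), via lithium enolate 22 (not isolated)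
Conditions: LiN(i-Pr)2, THF, −78 °C; then 21, −78 °C; AcOH quench
Reagents that add atoms: none
Why: Aldol addition of the lithium ester enolate, generated at −78 °C where β-elimination of the silyloxy group is slow, forms the C7–C11 bond; the two new centres arise as a mixture that does not matter, as both become trigonal.

Step 13
Reactants: 23 aldol adduct
Product: 24 β-keto ester
Conditions: Dess–Martin periodinane, pyridine, CH2Cl2, 0 → 25 °C
Reagents that add atoms: none
Why: Dess–Martin oxidation of the β-hydroxy ester under pyridine buffering should give the β-keto ester without acid-induced loss of the TES ethers or epimerisation at C8.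

Step 14
Reactants: 24 β-keto ester
Product: 26 (Z)-enol triflate (fragment 2), via lithium enolate 25 (not isolated)
Conditions: LiN(SiMe3)2, toluene, −78 °C; Tf2O, −78 → 0 °C
Reagents that add atoms: triflic anhydride O=S(=O)(OS(=O)(=O)C(F)(F)F)C(F)(F)F
Why: O-Sulfonylation of the lithium enolate, in which lithium bridges the enolate and ester oxygens, fixes the triflate cis to the ester (Z enol triflate), the geometry needed for lactonisation after coupling.

Step 15
Reactants: 15 C6 aldehyde; 26 enol triflate
Product: 29 butenolide diene, via alkenylchromium dichloride 27 (not isolated), via chromium alkoxide adduct 28 (not isolated)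
Conditions: CrCl2 (6 equiv), NiCl2 (2 mol %), degassed DMF, 25 °C; aqueous work-up
Reagents that add atoms: none
Why: Nozaki–Hiyama–Kishi reaction, in which zerovalent nickel inserts into the enol triflate, transmetalation gives the alkenyl derivative of trivalent chromium with retention of geometry, this adds chemoselectively to the aldehyde, and the C6 alkoxide (cis to the ester across C7=C11) closes the butenolide by acyl substitution; C6 is set by attack anti to the quaternary C4 in the conformer where chromium bridges the C1 and aldehyde oxygens, the sense also predicted by the Felkin–Anh model with C4 as the large group.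

Step 16
Reactants: 29 butenolide diene
Product: 30 trans-fused tricycle (ring A, seven-membered ring, butenolide) with C9=C10 olefin
Conditions: second-generation Grubbs catalyst (10 mol %), toluene, 80 °C, argon sparge
Reagents that add atoms: none
Why: Ring-closing metathesis, initiated at the monosubstituted vinyl group and closing onto the isopropenyl group, should form the trisubstituted C9=C10 olefin of the seven-membered ring, trans-fused to ring A because the C1 and C5 substituents were set trans; the tetrasubstituted butenolide olefin takes no part.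

Step 17
Reactants: 30 tricyclic olefin
Product: 31 saturated tricycle (C10–H cis to C1–OH)
Conditions: H2 (1 atm), [Ir(cod)(PCy3)(py)]PF6 (10 mol %), CH2Cl2, 25 °C
Reagents that add atoms: none
Why: Hydroxyl-directed hydrogenation, in which the cationic iridium complex binds the allylic C1 hydroxyl and delivers hydrogen to the C9=C10 face syn to it, sets C10 with H cis to the C1 hydroxyl and the C14 methyl trans, while the electron-poor tetrasubstituted butenolide olefin and the stannane are unaffected.

Step 18
Reactants: 31 bis-triethylsilyl ether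
Product: 32 C1,C8,C13-triol (C3 TBS ether retained)
Conditions: HF·pyridine, pyridine, THF, 0 → 25 °C
Reagents that add atoms: none
Why: Buffered HF·pyridine should remove the primary and secondary triethylsilyl ethers much faster than the hindered secondary TBS ether beside the quaternary stannane, and the buffered medium avoids acid-induced loss of the β-silyloxy stannane.

Step 19
Reactants: 32 triol
Product: 33 C13 acetate
Conditions: Ac2O (1.1 equiv), 2,4,6-collidine, CH2Cl2, −20 → 0 °C
Reagents that add atoms: acetic anhydride CC(=O)OC(C)=O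
Why: Acylation with one equivalent of anhydride and a hindered pyridine base at low temperature distinguishes the primary C13 hydroxyl from the hindered secondary C8 and tertiary C1 hydroxyls.

Step 20
Reactants: 34 4-methylfuran-2(5H)-one
Product: 35 sodium (Z)-4-hydroxy-3-methylbut-2-enoate
Conditions: NaOH (1.0 equiv), H2O/MeOH, 0 → 25 °C; freeze-dry
Reagents that add atoms: sodium hydroxide [Na+].[OH-]
Why: Saponification opens the butenolide to the carboxylate with the Z geometry imposed by the ring; the salt is kept basic and dry to prevent relactonisation.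

Step 21
Reactants: 35 hydroxy carboxylate salt
Product: 36 (Z)-4-acetoxy-3-methylbut-2-enoic acid
Conditions: Ac2O, pyridine, 0 °C; cold dilute HCl to pH 3
Reagents that add atoms: acetic anhydride CC(=O)OC(C)=O
Why: Acetylation of the primary hydroxyl of the salt followed by careful acidification gives the Z acetoxy acid, which cannot relactonise once the hydroxyl is capped.

Step 22
Reactants: 33 C13 acetate; 36 side-chain acid
Product: 38 γ-hydroxystannane carrying both esters, via mixed anhydride 37 (not isolated)
Conditions: 36, 2,4,6-trichlorobenzoyl chloride, Et3N, toluene, 25 °C; then 33, DMAP, toluene, 25 °C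
Reagents that add atoms: none
Why: Yamaguchi esterification, in which the mixed anhydride acylates the hindered secondary C8 hydroxyl under DMAP catalysis at room temperature, is mild enough to keep the Z enoate geometry, leaves the tertiary C1 hydroxyl alone and retains the C8 configuration because no C–O bond is broken.

Step 23
Reactants: 38 γ-hydroxystannane
Product: 40 ten-membered (Z)-4-en-1-one germacranolide (C3 TBS ether), via alkoxylead triacetate 39 (not isolated)
Conditions: Pb(OAc)4 (1.2 equiv), benzene, 60–80 °C
Reagents that add atoms: none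
Why: The tertiary C1 hydroxyl exchanges onto tetravalent lead, and as the O–Pb bond breaks with reduction to divalent lead the C1–C5 σ-electrons fold into the new C1=O while the electron-rich tertiary C4–Sn bond, held roughly anti-periplanar to C1–C5, takes up the positive charge developing at C5 to give C4=C5 as Me3Sn leaves as its acetate. This is the oxidative 1,4-fragmentation of γ-hydroxystannanes (a tin-assisted Grob-type fragmentation), a known route from bicyclic stannyl carbinols to medium-ring enones, here applied to a hydroazulene. No ring is closed: the bond shared by ring A and the seven-membered ring is cut, so the ten-membered carbocycle emerges from the periphery of the bicycle without the entropic or transannular cost of a medium-ring closure. No stereocentre is created; C3, C6, C8 and C10 are carried through and C1, C4 and C5 become trigonal. The step needs cleavage of C1–C5 rather than C1–C2 or C1–C10, secured by the β-stannyl stabilisation available only at C5, and a Z olefin, secured by the cis relation of SnMe3 and C6 on ring A (Sn trans to H5), which under anti-periplanar cleavage leaves C3 and C6 on the same side of C4=C5. The esters, the butenolide and the silyl ether are inert to Pb(OAc)4, and the non-basic medium spares the C10 centre now α to the ketone.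

Step 24
Reactants: 40 silyl ether
Product: 41 (Z)-4-en-3-ol germacranolide
Conditions: HF·pyridine, THF, 0 → 25 °C
Reagents that add atoms: none
Why: Cleavage of the secondary allylic TBS ether with HF·pyridine is acidic rather than basic and should therefore spare the acetates, the enoate, the lactone and the β-oxygenated ketone with its C10 α-stereocentre.

Step 25
Reactants: 41 allylic alcohol
Product: 42 target CNP0232076.1
Conditions: mCPBA, CH2Cl2, 0 °C; aq. NaHCO3/Na2S2O3 work-up
Reagents that add atoms: 3-chloroperbenzoic acid OOC(=O)c1cccc(Cl)c1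
Why: Hydroxyl-directed peracid epoxidation (Henbest type): in the Z allylic alcohol, A(1,3) strain with C6 keeps the C3 hydrogen near the olefin plane and the hydroxyl about 120° out of it, so the hydrogen-bonded peracid attacks the peripheral face syn to the hydroxyl and should give the threo epoxy alcohol (oxirane oxygen trans to the C3 oxygen across the ring), the sense known for peracids with acyclic Z allylic alcohols and medium-ring Z-cycloalkenols (a vanadium/hydroperoxide system favours the opposite face there, which is why it is not used); only the electron-rich C4=C5 olefin reacts, the butenolide and enoate olefins being electron-poor and Baeyer–Villiger oxidation of the C1 ketone slow at 0 °C.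

**Compound list**

1 | (S)-4-(tert-butyldimethylsilyloxy)cyclopent-2-en-1-one | O=C1C[C@H](O[Si](C)(C)C(C)(C)C)C=C1 | starting material
2 | trimethylsilyl enol ether of trans-4-(tert-butyldimethylsilyloxy)-3-methylcyclopentanone | C[Si](C)(C)OC1=C[C@H](C)[C@@H](O[Si](C)(C)C(C)(C)C)C1 | intermediate
3 | (S)-4-(tert-butyldimethylsilyloxy)-3-methylcyclopent-2-en-1-one | O=C1C[C@H](O[Si](C)(C)C(C)(C)C)C(C)=C1 | intermediate
4 | (S)-4-(tert-butyldimethylsilyloxy)-2-iodo-3-methylcyclopent-2-en-1-one | O=C1C[C@H](O[Si](C)(C)C(C)(C)C)C(C)=C1I | intermediate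
5 | (tributylstannyl)methanol | OC[Sn](CCCC)(CCCC)CCCC | starting material
6 | (S)-4-(tert-butyldimethylsilyloxy)-2-(hydroxymethyl)-3-methylcyclopent-2-en-1-one | O=C1C[C@H](O[Si](C)(C)C(C)(C)C)C(C)=C1CO | intermediate
7 | (S)-4-(tert-butyldimethylsilyloxy)-3-methyl-2-(triethylsilyloxymethyl)cyclopent-2-en-1-one (ring A enone) | O=C1C[C@H](O[Si](C)(C)C(C)(C)C)C(C)=C1CO[Si](CC)(CC)CC | intermediate
8 | lithium C1–C5 enolate of 9 | [Li]OC1=C(CO[Si](CC)(CC)CC)[C@](C)([Sn](C)(C)C)[C@@H](O[Si](C)(C)C(C)(C)C)C1 | intermediate
9 | 4-(tert-butyldimethylsilyloxy)-3-methyl-2-(triethylsilyloxymethyl)-3-(trimethylstannyl)cyclopentan-1-one; Sn trans to OTBS, CH2OTES cis to Sn | O=C1C[C@H](O[Si](C)(C)C(C)(C)C)[C@@](C)([Sn](C)(C)C)[C@H]1CO[Si](CC)(CC)CC | intermediate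
10 | 2-bromopropene | CC(Br)=C | starting material
11 | isopropenyllithium | [Li]C(C)=C | intermediate
12 | isopropenylcerium dichloride | CC(=C)[Ce](Cl)Cl | intermediate
13 | C1 isopropenyl carbinol of ring A with CH2OTES arm; C1–OH cis to the C5 arm | CC[Si](CC)(CC)OC[C@@H]1[C@](C)([Sn](C)(C)C)[C@@H](O[Si](C)(C)C(C)(C)C)C[C@@]1(O)C(C)=C | intermediate
14 | dimethyl(alkoxy)sulfonium chloride from the C6 oxygen of 13 | C[S+](C)OC[C@@H]1[C@](C)([Sn](C)(C)C)[C@@H](O[Si](C)(C)C(C)(C)C)C[C@@]1(O)C(C)=C.[Cl-] | intermediate
15 | ring A C6 aldehyde with free tertiary C1 hydroxyl | O=C[C@@H]1[C@](C)([Sn](C)(C)C)[C@@H](O[Si](C)(C)C(C)(C)C)C[C@@]1(O)C(C)=C | intermediate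
16 | methyl 3-hydroxypropanoate | COC(=O)CCO | starting material
17 | methyl 3-(triethylsilyloxy)propanoate | COC(=O)CCO[Si](CC)(CC)CC | intermediate
18 | (S)-but-3-ene-1,2-diol | OC[C@@H](O)C=C | starting material
19 | (S)-1,2-bis(triethylsilyloxy)but-3-ene | CC[Si](CC)(CC)OC[C@@H](O[Si](CC)(CC)CC)C=C | intermediate
20 | dimethyl(alkoxy)sulfonium chloride from the primary oxygen of 19 | C[S+](C)OC[C@@H](O[Si](CC)(CC)CC)C=C.[Cl-] | intermediate
21 | (S)-2-(triethylsilyloxy)but-3-enal | O=C[C@@H](O[Si](CC)(CC)CC)C=C | intermediate
22 | lithium enolate of 17 | COC(O[Li])=CCO[Si](CC)(CC)CC | intermediate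
23 | methyl 3-hydroxy-4-(triethylsilyloxy)-2-(triethylsilyloxymethyl)hex-5-enoate, (4S), mixture at C2 and C3 | COC(=O)C(CO[Si](CC)(CC)CC)C(O)[C@@H](O[Si](CC)(CC)CC)C=C | intermediate
24 | methyl 3-oxo-4-(triethylsilyloxy)-2-(triethylsilyloxymethyl)hex-5-enoate, (4S) | COC(=O)C(CO[Si](CC)(CC)CC)C(=O)[C@@H](O[Si](CC)(CC)CC)C=C | intermediate
25 | lithium (Z)-enolate of 24, O–Li cis to the ester | COC(=O)/C(CO[Si](CC)(CC)CC)=C(\O[Li])[C@@H](O[Si](CC)(CC)CC)C=C | intermediate
26 | fragment 2: methyl (Z)-4-(triethylsilyloxy)-2-(triethylsilyloxymethyl)-3-(trifluoromethylsulfonyloxy)hexa-2,5-dienoate, (4S) | COC(=O)/C(CO[Si](CC)(CC)CC)=C(\OS(=O)(=O)C(F)(F)F)[C@@H](O[Si](CC)(CC)CC)C=C | intermediate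
27 | alkenylchromium dichloride from 26, Cr cis to the ester | COC(=O)/C(CO[Si](CC)(CC)CC)=C(\[Cr](Cl)Cl)[C@@H](O[Si](CC)(CC)CC)C=C | intermediate
28 | open coupling adduct as its C6 chromium alkoxide | COC(=O)/C(CO[Si](CC)(CC)CC)=C(/[C@@H](O[Si](CC)(CC)CC)C=C)[C@H](O[Cr](Cl)Cl)[C@@H]1[C@](C)([Sn](C)(C)C)[C@@H](O[Si](C)(C)C(C)(C)C)C[C@@]1(O)C(C)=C | intermediate
29 | butenolide diene: 12,6-lactone on ring A carbinol, with C8 vinyl carbinol TES ether and C1 isopropenyl | C=C[C@H](O[Si](CC)(CC)CC)C1=C(CO[Si](CC)(CC)CC)C(=O)O[C@@H]1[C@@H]2[C@](C)([Sn](C)(C)C)[C@@H](O[Si](C)(C)C(C)(C)C)C[C@@]2(O)C(C)=C | intermediate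
30 | trans-fused tricycle with C9=C10 olefin | CC1=C[C@H](O[Si](CC)(CC)CC)C2=C(CO[Si](CC)(CC)CC)C(=O)O[C@@H]2[C@@H]3[C@](C)([Sn](C)(C)C)[C@@H](O[Si](C)(C)C(C)(C)C)C[C@@]13O | intermediate
31 | saturated tricycle, C10–H cis to C1–OH, C8 and C13 TES ethers | CC[Si](CC)(CC)OCC1=C2[C@@H](O[Si](CC)(CC)CC)C[C@H](C)[C@]3(O)C[C@H](O[Si](C)(C)C(C)(C)C)[C@@](C)([Sn](C)(C)C)[C@H]3[C@H]2OC1=O | intermediate
32 | C1,C8,C13-triol, C3 TBS ether | OCC1=C2[C@@H](O)C[C@H](C)[C@]3(O)C[C@H](O[Si](C)(C)C(C)(C)C)[C@@](C)([Sn](C)(C)C)[C@H]3[C@H]2OC1=O | intermediate
33 | C13 acetate, C8 and C1 hydroxyls free | CC(=O)OCC1=C2[C@@H](O)C[C@H](C)[C@]3(O)C[C@H](O[Si](C)(C)C(C)(C)C)[C@@](C)([Sn](C)(C)C)[C@H]3[C@H]2OC1=O | intermediate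
34 | 4-methylfuran-2(5H)-one | CC1=CC(=O)OC1 | starting material
35 | sodium (Z)-4-hydroxy-3-methylbut-2-enoate | [Na+].[O-]C(=O)/C=C(/C)CO | intermediate
36 | (Z)-4-acetoxy-3-methylbut-2-enoic acid | OC(=O)/C=C(/C)COC(C)=O | intermediate
37 | mixed anhydride of 36 with 2,4,6-trichlorobenzoic acid | CC(=O)OC/C(C)=C\C(=O)OC(=O)c1c(Cl)cc(Cl)cc1Cl | intermediate
38 | γ-hydroxystannane fragmentation precursor with C13 acetate and C8 (Z)-4-acetoxy-3-methylbut-2-enoate | CC(=O)OCC1=C2[C@@H](OC(=O)/C=C(/C)COC(C)=O)C[C@H](C)[C@]3(O)C[C@H](O[Si](C)(C)C(C)(C)C)[C@@](C)([Sn](C)(C)C)[C@H]3[C@H]2OC1=O | intermediate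
39 | C1 alkoxylead triacetate of 38 | CC(=O)OCC1=C2[C@@H](OC(=O)/C=C(/C)COC(C)=O)C[C@H](C)[C@]3(O[Pb](OC(C)=O)(OC(C)=O)OC(C)=O)C[C@H](O[Si](C)(C)C(C)(C)C)[C@@](C)([Sn](C)(C)C)[C@H]3[C@H]2OC1=O | intermediate
40 | ten-membered (Z)-4-en-1-one germacranolide, C3 TBS ether | CC(=O)OCC1=C2[C@@H](OC(=O)/C=C(/C)COC(C)=O)C[C@H](C)C(=O)C[C@H](O[Si](C)(C)C(C)(C)C)/C(C)=C\[C@H]2OC1=O | intermediate
41 | ten-membered (Z)-4-en-1-one germacranolide, free C3 hydroxyl | CC(=O)OCC1=C2[C@@H](OC(=O)/C=C(/C)COC(C)=O)C[C@H](C)C(=O)C[C@H](O)/C(C)=C\[C@H]2OC1=O | intermediate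
42 | CNP0232076.1: (3S,4R,5S,6S,8S,10S)-13-acetoxy-8-[(Z)-4-acetoxy-3-methylbut-2-enoyloxy]-4,5-epoxy-3-hydroxy-1-oxogermacr-7(11)-en-12,6-olide | CC(=O)OCC1=C2[C@@H](OC(=O)/C=C(/C)COC(C)=O)C[C@H](C)C(=O)C[C@H](O)[C@@]3(C)O[C@H]3[C@H]2OC1=O | target

**Totals**

Total step count: 25. Longest linear sequence: 17 steps (steps 1–8, 15–19, 22–25).

**Steps most likely to fail**

Step 15 (Ni/Cr coupling with lactonisation). Insertion and transmetalation at the fully substituted, doubly flanked enol triflate may be slower than retro-aldol cleavage or C5 epimerisation of the β-hydroxy aldehyde, and facial selectivity at C6 may be low if chromium does not bridge the C1 and C6 oxygens in DMF. The fallback sets out from 26 and 15 and returns at 29. Triflate 26 would be stannylated with Me3SnSnMe3, Pd(PPh3)4 and LiCl in THF at 60 °C to the (Z)-alkenylstannane F1, then iododestannylated with I2 in CH2Cl2 at 0 °C to the (Z)-β-iodo enoate F2. Iodine–magnesium exchange with i-PrMgCl·LiCl in THF at −40 °C would give the ester-chelated alkenylmagnesium chloride F3. Adding F3 (2.2 equiv, the first equivalent being consumed by the tertiary hydroxyl) to aldehyde 15 at −78 °C would proceed through a magnesium chelate of the C1 and C6 oxygens, which enforces the same facial sense, and the magnesium alkoxide would close the butenolide on warming to give 29.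

Step 23 (oxidative fragmentation). Ligand exchange of the hindered tertiary hydroxyl on lead may be slower than destannylative elimination toward C3 with loss of the silyloxy group, or than acetolysis of the C–Sn bond, and cleavage of C1–C2 or C1–C10 may compete. The fallback sets out from 38 and returns at 40, cutting the same bond in a one-electron manifold. PhI(OAc)2 and I2 under visible light in cyclohexane/CH2Cl2 at 25 °C would convert 38 into the tertiary hypoiodite F4. Its alkoxy radical undergoes β-scission of C1–C5, the only scission that gives a β-stannyl radical, and the C5 radical expels the trimethylstannyl radical faster than it rotates, giving the Z enone 40 (alkoxy-radical fragmentation of the Suárez type combined with β-elimination of a stannyl radical).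

Step 25 (directed epoxidation). The ring conformation rather than the hydroxyl may steer the peracid, giving poor facial selectivity, or the acid by-product may open the oxirane transannularly. The fallback sets out from 40 and returns at 42, delivering oxygen to the silyl ether under reagent control. Shi epoxidation of 40 with the fructose-derived ketone (the enantiomer whose spiro transition state places the oxirane oxygen trans to the C3 oxygen; both antipodes are accessible) and Oxone (2KHSO5·KHSO4·K2SO4) in MeCN/dimethoxymethane/aqueous buffer at pH 8–9 and 0 °C would give the epoxy silyl ether F5. HF·pyridine in THF would then remove the TBS group to give 42.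

**Further compounds**

F1 | step 15 | methyl (Z)-4-(triethylsilyloxy)-2-(triethylsilyloxymethyl)-3-(trimethylstannyl)hexa-2,5-dienoate, (4S) | COC(=O)/C(CO[Si](CC)(CC)CC)=C(\[Sn](C)(C)C)[C@@H](O[Si](CC)(CC)CC)C=C
F2 | step 15 | methyl (Z)-3-iodo-4-(triethylsilyloxy)-2-(triethylsilyloxymethyl)hexa-2,5-dienoate, (4S) | COC(=O)/C(CO[Si](CC)(CC)CC)=C(\I)[C@@H](O[Si](CC)(CC)CC)C=C
F3 | step 15 | alkenylmagnesium chloride from F2, Mg cis to the ester | COC(=O)/C(CO[Si](CC)(CC)CC)=C(\[Mg]Cl)[C@@H](O[Si](CC)(CC)CC)C=C
F4 | step 23 | C1 hypoiodite of 38 | CC(=O)OCC1=C2[C@@H](OC(=O)/C=C(/C)COC(C)=O)C[C@H](C)[C@]3(OI)C[C@H](O[Si](C)(C)C(C)(C)C)[C@@](C)([Sn](C)(C)C)[C@H]3[C@H]2OC1=O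
F5 | step 25 | 4,5-epoxide of 40, C3 TBS ether | CC(=O)OCC1=C2[C@@H](OC(=O)/C=C(/C)COC(C)=O)C[C@H](C)C(=O)C[C@H](O[Si](C)(C)C(C)(C)C)[C@@]3(C)O[C@H]3[C@H]2OC1=O
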